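**Retrosynthetic overview** (germacrane numbering)
1. Target ⇒ cyclodecadienone 31 by Luche reduction at C9, acylation of O8 with (R)-(2-methyloxiran-2-yl)acetic acid, and oxidative lactonisation of the C6/C12 diol.
2. Feature: the Z C1=C10 alkene fits inside a cyclohexene (ring A: C10, C1, C2, C3, C4, C9), and a transannular C4–C9 bond folds the ten-membered ring into a trans-decalin (ring B: C4–C9) in which an equatorial C5 sulfonate and the C9 alkoxide are 1,3-related. Hence 31 ⇒ mesylate 29 by Wharton–Grob fragmentation.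
3. 29 ⇒ ring B of (S)-carvone (C7): C4/C5 by reductive alkylation of a cis-epoxy ketone, O8 and O6 by enolate oxidations, the axial C8 and equatorial C5 alcohols by ketone reductions in the rigid decalin. An epoxide opening of a C5=C6 alkene there would give the diaxial diol (C5 and C6 both inverted) and is not used.
4. Ring A by isopropenyl addition at C9 and ring-closing metathesis with a C4 butenyl chain.
5. Order of rings: ring B (carvone) → ring A (metathesis) → ten-membered ring (fragmentation) → lactone.

Key step: step 22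

Remark: C11 is the carbon on C7, C12 its oxygenated carbon, C13 its methylene, C14 the methyl on C10, C15 the methyl on C4; relative configurations are given against the C7 side chain.
Assumption: 4-iodobut-1-ene, (S)-2-methylglycidol and THF solutions of isopropenyl- and vinylmagnesium bromide are bought; O12 is carried as a triisopropylsilyl ether so that a temporary triethylsilyl ether on O5 can be cleaved beside it.

Step 1
Reactants: 1 (S)-carvone
Product: 2 10-chlorocarvone
Conditions: Ca(OCl)2, CO2 (solid), CH2Cl2/H2O, 0 °C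
Reagents that add atoms: calcium hypochlorite, [Ca+2].[O-]Cl.[O-]Cl
Why: Ene-type allylic chlorination by HOCl formed in situ should occur only at the electron-rich 1,1-disubstituted alkene (the enone alkene is deactivated) and leaves C7 untouched.

Step 2
Reactants: 2 10-chlorocarvone
Product: 3 allylic acetate
Conditions: KOAc, Bu4NI (cat.), DMF, 50 °C
Reagents that add atoms: potassium acetate, CC(=O)[O-].[K+]
Why: SN2 displacement of the primary allylic chloride by acetate, assisted by iodide exchange.

Step 3
Reactants: 3 allylic acetate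
Product: 4 10-hydroxycarvone
Conditions: K2CO3 (0.2 equiv), MeOH, 0 °C
Reagents that add atoms: none
Why: Base-catalysed transesterification frees the primary allylic alcohol, and short exposure at 0 °C should avoid conjugate addition to the enone.

Step 4
Reactants: 4 10-hydroxycarvone
Product: 5 silyloxy carvone
Conditions: i-Pr3SiCl, imidazole, DMF, rt
Reagents that add atoms: chlorotriisopropylsilane, CC(C)[Si](Cl)(C(C)C)C(C)C
Why: Silylation of the only hydroxyl gives an ether that is stable to base, hydride, organometallics and brief dissolving-metal conditions.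

Step 5
Reactants: 5 silyloxy carvone
Product: 6 cis allylic alcohol
Conditions: NaBH4, CeCl3·7H2O, MeOH, −78 °C
Reagents that add atoms: none
Why: Luche 1,2-reduction with axial hydride delivery should give the C9 alcohol cis to the C7 side chain, as for carvone itself; this centre only serves to direct step 6.

Step 6
Reactants: 6 cis allylic alcohol
Product: 7 cis epoxy alcohol
Conditions: VO(acac)2 (cat.), t-BuOOH, CH2Cl2, 0 °C → rt
Reagents that add atoms: tert-butyl hydroperoxide, CC(C)(C)OO
Why: Hydroxyl-directed vanadium-catalysed epoxidation delivers oxygen to C4=C5 on the face of the C9 hydroxyl, hence cis to the C7 side chain, and the second alkene has no free hydroxyl to bind the metal.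

Step 7
Reactants: 7 cis epoxy alcohol
Product: 8 cis epoxy ketone
Conditions: Dess–Martin periodinane, NaHCO3, CH2Cl2, rt
Reagents that add atoms: none
Why: Buffered periodinane oxidation of the secondary alcohol restores the C9 ketone without opening the epoxide.

Step 8
Reactants: 8 cis epoxy ketone; 9 4-iodobut-1-ene
Product: 11 butenyl aldol, via dilithium enolate alkoxide 10 (not isolated)
Conditions: Li (2.2 equiv), NH3(l)/THF, −78 °C; then 9 (5 equiv), −78 → −33 °C; NH4Cl
Reagents that add atoms: none
Why: Two-electron reduction cleaves the C4–O bond to give the C9(4)-enolate/C5-alkoxide regiospecifically (reductive alkylation of an α,β-epoxy ketone), and the iodide should add to C4 opposite the adjacent C5 lithium alkoxide, so the butenyl group ends trans to O5 and to the C7 side chain while C5 keeps the epoxide configuration.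

Step 9
Reactants: 11 butenyl aldol
Product: 12 triethylsilyl ether
Conditions: Et3SiOTf, 2,6-lutidine, CH2Cl2, −78 °C
Reagents that add atoms: triethylsilyl trifluoromethanesulfonate, CC[Si](CC)(CC)OS(=O)(=O)C(F)(F)F
Why: Silylation of the hindered C5 alcohol under non-basic conditions avoids retro-aldol cleavage and masks O5 until the C8/C9 work is done.

Step 10
Reactants: 12 triethylsilyl ether
Product: 14 C8 hydroxy ketone, via lithium enolate 13 (not isolated)
Conditions: LiN(i-Pr)2, THF, −78 °C; then 3-phenyl-2-(phenylsulfonyl)oxaziridine, −78 °C; NH4Cl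
Reagents that add atoms: 3-phenyl-2-(phenylsulfonyl)oxaziridine, O=S(=O)(c1ccccc1)N1OC1c1ccccc1
Why: The ketone can enolise only toward C8, and enolate oxidation by the N-sulfonyloxaziridine should occur opposite the neighbouring C7 side chain and the axial C4 methyl, giving the C8 alcohol trans to the side chain.

Step 11
Reactants: 14 C8 hydroxy ketone; 15 isopropenylmagnesium bromide
Product: 17 tertiary carbinol, via magnesium alkoxide chelate 16 (not isolated)
Conditions: 15 (3.5 equiv), THF/CH2Cl2, −78 → −30 °C; NH4Cl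
Reagents that add atoms: none
Why: Grignard 1,2-addition to the magnesium chelate of the α-alkoxide ketone (Cram-chelate control): axial attack would pass the syn-axial hydrogens at C5 and C7 and end gauche to the magnesium-bound O8, so equatorial attack on the face of the C8 hydrogen should give the C9 alcohol cis to O8 with the isopropenyl group trans to the butenyl chain.

Step 12
Reactants: 17 tertiary carbinol
Product: 18 trans-decalin diol
Conditions: RuCl2(=CHPh)(PCy3)(H2IMes) (second-generation Grubbs catalyst, 5 mol%), CH2Cl2, 40 °C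
Reagents that add atoms: none
Why: Ring-closing metathesis of the butenyl vinyl group with the isopropenyl group on adjacent trans-diequatorial positions closes ring A as a trisubstituted cyclohexene, necessarily Z, and the hindered C11 methylene should stay out.

Step 13
Reactants: 18 trans-decalin diol
Product: 19 C8 ketone
Conditions: (COCl)2, DMSO, CH2Cl2, −78 °C; Et3N, −78 → −20 °C
Reagents that add atoms: none
Why: Swern oxidation converts the secondary C8 alcohol into the ketone, while the tertiary C9 alcohol cannot be oxidised.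

Step 14
Reactants: 19 C8 ketone
Product: 20 trans-diaxial diol
Conditions: NaBH4, MeOH/CH2Cl2, −40 °C
Reagents that add atoms: none
Why: In the rigid trans-decalin, axial hydride attack at C8 is blocked by the 1,3-diaxial C4 methyl, so hydride should enter from the other face (helped by the boron-bound C9 alkoxide) and give the axial C8 alcohol, trans to the C9 hydroxyl and cis to the C7 side chain; this is a net inversion of C8 by oxidation–reduction.

Step 15
Reactants: 20 trans-diaxial diol
Product: 21 PMB ether
Conditions: NaH, 4-MeOC6H4CH2Br, Bu4NI (cat.), THF/DMF, 0 °C → rt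
Reagents that add atoms: 4-methoxybenzyl bromide, COc1ccc(CBr)cc1
Why: Williamson etherification should take the secondary C8 alkoxide, since the tertiary C9 hydroxyl is far more hindered.

Step 16
Reactants: 21 PMB ether
Product: 22 C5 alcohol
Conditions: HF·pyridine, pyridine, THF, 0 °C
Reagents that add atoms: none
Why: Buffered fluoride cleaves the secondary triethylsilyl ether and should leave the bulkier triisopropylsilyl ether, the benzylic ether and the tertiary allylic alcohol intact.

Step 17
Reactants: 22 C5 alcohol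
Product: 23 C5 ketone
Conditions: Dess–Martin periodinane, NaHCO3, CH2Cl2, 0 °C → rt
Reagents that add atoms: none
Why: Periodinane oxidation of the only secondary alcohol under buffered, non-basic conditions gives the β-hydroxy ketone without retro-aldol cleavage.

Step 18
Reactants: 23 C5 ketone
Product: 26 C6 hydroxy ketone, via bis-silyl enol ether 24 (not isolated), via silyloxy epoxide 25 (not isolated)
Conditions: Me3SiOTf, Et3N, CH2Cl2, 0 °C; then dimethyldioxirane, acetone/CH2Cl2, −78 → −40 °C; then citric acid, MeOH, 0 °C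
Reagents that add atoms: dimethyldioxirane, CC1(C)OO1
Why: Rubottom oxidation: soft enolisation can only go toward C6 and also silylates the C9 hydroxyl (no alkoxide, no retro-aldol), the silyl enol ether should be epoxidised much faster than the other alkenes and opposite the axial C4 methyl and axial C8 ether, and mild acid then unveils the equatorial C6 alcohol trans to the C7 side chain.

Step 19
Reactants: 26 C6 hydroxy ketone
Product: 27 C6 silyl ether
Conditions: t-BuMe2SiOTf (1.1 equiv), 2,6-lutidine, CH2Cl2, −78 °C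
Reagents that add atoms: tert-butyldimethylsilyl trifluoromethanesulfonate, CC(C)(C)[Si](C)(C)OS(=O)(=O)C(F)(F)F
Why: At low temperature the secondary α-ketol hydroxyl should be silylated well before the axial tertiary C9 hydroxyl.

Step 20
Reactants: 27 C6 silyl ether
Product: 28 C5 alcohol
Conditions: Me4NBH(OAc)3, MeCN/AcOH, −30 °C
Reagents that add atoms: none
Why: Hydroxyl-directed (Evans–Saksena) reduction: the axial C9 hydroxyl binds the triacetoxyborohydride and delivers hydride across the 1,3-diaxial gap, which should give the equatorial C5 alcohol anti to the C9 hydroxyl and trans to the C6 silyl ether.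

Step 21
Reactants: 28 C5 alcohol
Product: 29 C5 mesylate
Conditions: MeSO2Cl, Et3N, CH2Cl2, −20 → 0 °C
Reagents that add atoms: methanesulfonyl chloride, CS(=O)(=O)Cl
Why: Sulfonylation through sulfene takes the secondary alcohol, leaves the tertiary C9 hydroxyl free for the fragmentation, and the amine is too weak a base to start it.

Step 22
Reactants: 29 C5 mesylate
Product: 31 cyclodecadienone, via potassium alkoxide 30 (not isolated)
Conditions: KOt-Bu (1.1 equiv), THF, 0 °C; pH 7 buffer
Reagents that add atoms: none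
Why: KOt-Bu deprotonates the tertiary C9 hydroxyl, and the alkoxide lone pair pushes into the C4–C9 bond while the antiperiplanar C5–O bond of the mesylate ionises, a concerted heterolytic (Grob) fragmentation that forms the C9 carbonyl and the C4=C5 alkene together. The closest known reaction type is the Wharton fragmentation of cyclic 1,3-diol monosulfonates to medium-ring alkenones. No ring is closed by bond formation: the ten-membered ring appears when the bond shared by the two six-membered rings is cut, so the mode is ring expansion by fragmentation, not cyclisation. No stereocentre is created (C4, C5 and C9 become trigonal; C6, C7 and C8 are carried over), and the only new stereo-element is the C4=C5 geometry. The step needs E at C4=C5 and Z at C1=C10: the trans-decalin chair holds the equatorial mesylate anti to C4–C9 and C3 anti to C6, which becomes the E alkene, and the Z alkene is inherited from the cyclohexene of ring A. Oxetane formation is geometrically closed to an equatorial leaving group, and one equivalent of base at 0 °C with a buffered quench should spare the C8 centre α to the new ketone.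

Step 23
Reactants: 31 cyclodecadienone
Product: 32 C6/C12 diol
Conditions: Bu4NF, AcOH, THF, 0 °C → rt
Reagents that add atoms: none
Why: Fluoride cleaves both silyl ethers, and the acetic acid buffer should prevent epimerisation at C8.

Step 24
Reactants: 32 C6/C12 diol
Product: 35 methylene lactone, via enal 33 (not isolated), via lactol 34 (not isolated)
Conditions: 2,2,6,6-tetramethylpiperidin-1-oxyl (cat.), PhI(OAc)2 (2.5 equiv), CH2Cl2, rt
Reagents that add atoms: none
Why: Oxidative lactonisation of a 1,4-diol: the nitroxyl catalyst selects the primary allylic alcohol, the enal is trapped by the C6 hydroxyl as a lactol and oxidised on to the α-methylene-γ-butyrolactone, whose trans fusion follows from the existing C6 and C7 centres.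

Step 25
Reactants: 35 methylene lactone
Product: 36 C8 hydroxy ketone
Conditions: DDQ, CH2Cl2/pH 7 buffer, 0 °C
Reagents that add atoms: none
Why: Oxidative cleavage of the 4-methoxybenzyl ether via its benzylic oxocarbenium ion frees O8 under neutral conditions that the dienone and lactone tolerate.

Step 26
Reactants: 37 (S)-2-methylglycidol; 38 vinylmagnesium bromide
Product: 39 pentenediol
Conditions: 38 (3 equiv), CuI (10 mol%), THF, −30 → 0 °C; NH4Cl
Reagents that add atoms: none
Why: Copper-catalysed SN2 opening of the epoxide at its unsubstituted carbon adds the vinyl group without touching the quaternary stereocentre.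

Step 27
Reactants: 39 pentenediol
Product: 41 allyl epoxide, via primary tosylate 40 (not isolated)
Conditions: NaH (2.2 equiv), 1-(p-tolylsulfonyl)imidazole, THF, 0 °C → rt
Reagents that add atoms: none
Why: One-pot sulfonylation of the primary alkoxide and 3-exo-tet closure by the tertiary alkoxide re-forms the epoxide on the former carbinol carbon, and the C–O bond at the stereocentre is never broken.

Step 28
Reactants: 41 allyl epoxide
Product: 42 epoxy acid
Conditions: RuCl3·3H2O (2 mol%), NaIO4, MeCN/EtOAc/pH 7 phosphate buffer, 0 °C; cold extraction at pH 4, used at once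
Reagents that add atoms: sodium periodate, [Na+].[O-]I(=O)(=O)=O; water, O
Why: RuO4-catalysed oxidative cleavage of the terminal alkene gives the carboxylic acid one carbon shorter, and the buffer keeps it as the carboxylate so that the epoxide is not opened by its own acid.

Step 29
Reactants: 36 C8 hydroxy ketone; 42 epoxy acid
Product: 43 C8 epoxy ester
Conditions: DCC, 4-(dimethylamino)pyridine (10 mol%), CH2Cl2, −20 → 0 °C
Reagents that add atoms: none
Why: Steglich esterification of the only free hydroxyl at low temperature with catalytic base should outrun base-induced opening of the β,γ-epoxy acyl unit.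

Step 30
Reactants: 43 C8 epoxy ester
Product: 44 target
Conditions: NaBH4, CeCl3·7H2O, MeOH, −78 °C
Reagents that add atoms: none
Why: Luche 1,2-reduction of the enone carbonyl, with cerium bridging the C9 carbonyl and the C8 oxygen so that hydride should arrive opposite the C7 branch and give the 8,9-erythro (9R) alcohol, while the cold conditions spare the methylene lactone and the epoxy ester.

**Compound list**
1 | (S)-(+)-carvone | CC1=CC[C@@H](CC1=O)C(C)=C | starting material
2 | (S)-10-chlorocarvone, (5S)-5-(3-chloroprop-1-en-2-yl)-2-methylcyclohex-2-en-1-one | CC1=CC[C@@H](CC1=O)C(=C)CCl | intermediate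
3 | (S)-10-acetoxycarvone | CC1=CC[C@@H](CC1=O)C(=C)COC(C)=O | intermediate
4 | (S)-10-hydroxycarvone | CC1=CC[C@@H](CC1=O)C(=C)CO | intermediate
5 | (S)-10-(triisopropylsilyloxy)carvone | CC1=CC[C@@H](CC1=O)C(=C)CO[Si](C(C)C)(C(C)C)C(C)C | intermediate
6 | (1S,5S)-2-methyl-5-[3-(triisopropylsilyloxy)prop-1-en-2-yl]cyclohex-2-en-1-ol, hydroxyl cis to the side chain | CC1=CC[C@@H](C[C@@H]1O)C(=C)CO[Si](C(C)C)(C(C)C)C(C)C | intermediate
7 | 4,5-epoxy-9-ol, epoxide, hydroxyl and C7 side chain all cis | C[C@]12O[C@@H]2C[C@@H](C[C@@H]1O)C(=C)CO[Si](C(C)C)(C(C)C)C(C)C | intermediate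
8 | 4,5-epoxy-9-ketone, epoxide cis to the C7 side chain | C[C@]12O[C@@H]2C[C@@H](CC1=O)C(=C)CO[Si](C(C)C)(C(C)C)C(C)C | intermediate
9 | 4-iodobut-1-ene | C=CCCI | starting material
10 | dilithium C9(4)-enolate C5-alkoxide | [Li+].[Li+].CC1=C([O-])C[C@H](C[C@H]1[O-])C(=C)CO[Si](C(C)C)(C(C)C)C(C)C | intermediate
11 | C9 ketone with quaternary C4 (methyl; but-3-enyl trans to the C7 side chain) and C5 hydroxyl cis to the C7 side chain | C=CCC[C@@]1(C)[C@H](O)C[C@@H](CC1=O)C(=C)CO[Si](C(C)C)(C(C)C)C(C)C | intermediate
12 | C5 triethylsilyl ether of 11 | C=CCC[C@@]1(C)[C@H](O[Si](CC)(CC)CC)C[C@@H](CC1=O)C(=C)CO[Si](C(C)C)(C(C)C)C(C)C | intermediate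
13 | lithium C8(9)-enolate of 12 | [Li+].C=CCC[C@@]1(C)[C@H](O[Si](CC)(CC)CC)C[C@@H](C=C1[O-])C(=C)CO[Si](C(C)C)(C(C)C)C(C)C | intermediate
14 | C8 hydroxy C9 ketone, C8 hydroxyl trans to the C7 side chain | C=CCC[C@@]1(C)[C@H](O[Si](CC)(CC)CC)C[C@@H]([C@@H](O)C1=O)C(=C)CO[Si](C(C)C)(C(C)C)C(C)C | intermediate
15 | isopropenylmagnesium bromide | CC(=C)[Mg]Br | starting material
16 | bromomagnesium C8 alkoxide of 14 (chelate with the C9 carbonyl) | C=CCC[C@@]1(C)[C@H](O[Si](CC)(CC)CC)C[C@@H]([C@@H](O[Mg]Br)C1=O)C(=C)CO[Si](C(C)C)(C(C)C)C(C)C | intermediate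
17 | C8,C9 cis-diol, tertiary C9 carbinol with isopropenyl cis to the C4 methyl | C=CCC[C@@]1(C)[C@H](O[Si](CC)(CC)CC)C[C@@H]([C@@H](O)[C@]1(O)C(C)=C)C(=C)CO[Si](C(C)C)(C(C)C)C(C)C | intermediate
18 | trans-decalin 1(10)-ene, C9 hydroxyl trans to the C4 methyl, C8 hydroxyl cis to the C9 hydroxyl | CC1=CCC[C@@]2(C)[C@H](O[Si](CC)(CC)CC)C[C@H](C(=C)CO[Si](C(C)C)(C(C)C)C(C)C)[C@@H](O)[C@]12O | intermediate
19 | C8 ketone of the trans-decalin (9-hydroxy) | CC1=CCC[C@@]2(C)[C@H](O[Si](CC)(CC)CC)C[C@H](C(=C)CO[Si](C(C)C)(C(C)C)C(C)C)C(=O)[C@]12O | intermediate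
20 | C8 axial alcohol, trans to the C9 hydroxyl and cis to the C7 side chain | CC1=CCC[C@@]2(C)[C@H](O[Si](CC)(CC)CC)C[C@H](C(=C)CO[Si](C(C)C)(C(C)C)C(C)C)[C@H](O)[C@]12O | intermediate
21 | C8 4-methoxybenzyl ether of 20 | CC1=CCC[C@@]2(C)[C@H](O[Si](CC)(CC)CC)C[C@H](C(=C)CO[Si](C(C)C)(C(C)C)C(C)C)[C@H](OCc3ccc(OC)cc3)[C@]12O | intermediate
22 | C5 alcohol (triethylsilyl removed) | CC1=CCC[C@@]2(C)[C@H](O)C[C@H](C(=C)CO[Si](C(C)C)(C(C)C)C(C)C)[C@H](OCc3ccc(OC)cc3)[C@]12O | intermediate
23 | C5 ketone, 9-hydroxy | CC1=CCC[C@@]2(C)C(=O)C[C@H](C(=C)CO[Si](C(C)C)(C(C)C)C(C)C)[C@H](OCc3ccc(OC)cc3)[C@]12O | intermediate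
24 | C5(6) trimethylsilyl enol ether, C9 trimethylsilyl ether | CC1=CCC[C@@]2(C)C(O[Si](C)(C)C)=C[C@H](C(=C)CO[Si](C(C)C)(C(C)C)C(C)C)[C@H](OCc3ccc(OC)cc3)[C@]12O[Si](C)(C)C | intermediate
25 | 5,6-epoxide of 24, oxygen opposite the C4 methyl | CC1=CCC[C@@]2(C)[C@@]3(O[Si](C)(C)C)O[C@H]3[C@H](C(=C)CO[Si](C(C)C)(C(C)C)C(C)C)[C@H](OCc4ccc(OC)cc4)[C@]12O[Si](C)(C)C | intermediate
26 | C6 hydroxy C5 ketone, C6 hydroxyl trans to the C7 side chain | CC1=CCC[C@@]2(C)C(=O)[C@@H](O)[C@H](C(=C)CO[Si](C(C)C)(C(C)C)C(C)C)[C@H](OCc3ccc(OC)cc3)[C@]12O | intermediate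
27 | C6 tert-butyldimethylsilyl ether of 26 | CC1=CCC[C@@]2(C)C(=O)[C@@H](O[Si](C)(C)C(C)(C)C)[C@H](C(=C)CO[Si](C(C)C)(C(C)C)C(C)C)[C@H](OCc3ccc(OC)cc3)[C@]12O | intermediate
28 | C5 equatorial alcohol, trans to O6 and anti to the C9 hydroxyl | CC1=CCC[C@@]2(C)[C@H](O)[C@@H](O[Si](C)(C)C(C)(C)C)[C@H](C(=C)CO[Si](C(C)C)(C(C)C)C(C)C)[C@H](OCc3ccc(OC)cc3)[C@]12O | intermediate
29 | 9-hydroxy trans-decalin C5 mesylate (fragmentation precursor) | CC1=CCC[C@@]2(C)[C@H](OS(C)(=O)=O)[C@@H](O[Si](C)(C)C(C)(C)C)[C@H](C(=C)CO[Si](C(C)C)(C(C)C)C(C)C)[C@H](OCc3ccc(OC)cc3)[C@]12O | intermediate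
30 | potassium C9 alkoxide of 29 | [K+].CC1=CCC[C@@]2(C)[C@H](OS(C)(=O)=O)[C@@H](O[Si](C)(C)C(C)(C)C)[C@H](C(=C)CO[Si](C(C)C)(C(C)C)C(C)C)[C@H](OCc3ccc(OC)cc3)[C@]12[O-] | intermediate
31 | (1(10)Z,4E)-cyclodecadien-9-one with O6 silyl, O8 4-methoxybenzyl, O12 silyl | CC(C)(C)[Si](C)(C)O[C@@H]1/C=C(\C)CC/C=C(/C)C(=O)[C@@H](OCc2ccc(OC)cc2)[C@H]1C(=C)CO[Si](C(C)C)(C(C)C)C(C)C | intermediate
32 | C6/C12 diol of the cyclodecadienone | O[C@@H]1/C=C(\C)CC/C=C(/C)C(=O)[C@@H](OCc2ccc(OC)cc2)[C@H]1C(=C)CO | intermediate
33 | C12 enal, C6 hydroxyl free | O[C@@H]1/C=C(\C)CC/C=C(/C)C(=O)[C@@H](OCc2ccc(OC)cc2)[C@H]1C(=C)C=O | intermediate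
34 | 6,12-lactol (both anomers) | C=C1C(O)O[C@@H]2/C=C(\C)CC/C=C(/C)C(=O)[C@@H](OCc3ccc(OC)cc3)[C@@H]12 | intermediate
35 | trans-fused α-methylene-γ-butyrolactone, C9 ketone, O8 4-methoxybenzyl | C=C1C(=O)O[C@@H]2/C=C(\C)CC/C=C(/C)C(=O)[C@@H](OCc3ccc(OC)cc3)[C@@H]12 | intermediate
36 | C8 hydroxy C9 ketone lactone | C=C1C(=O)O[C@@H]2/C=C(\C)CC/C=C(/C)C(=O)[C@@H](O)[C@@H]12 | intermediate
37 | (S)-2-methylglycidol, [(2S)-2-methyloxiran-2-yl]methanol | C[C@]1(CO)CO1 | starting material
38 | vinylmagnesium bromide | C=C[Mg]Br | starting material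
39 | (2R)-2-methylpent-4-ene-1,2-diol | C=CC[C@@](C)(O)CO | intermediate
40 | primary p-toluenesulfonate of 39 | C=CC[C@@](C)(O)COS(=O)(=O)c1ccc(C)cc1 | intermediate
41 | (2R)-2-methyl-2-(prop-2-en-1-yl)oxirane | C=CC[C@]1(C)CO1 | intermediate
42 | [(2R)-2-methyloxiran-2-yl]acetic acid | OC(=O)C[C@]1(C)CO1 | intermediate
43 | C8 [(2R)-2-methyloxiran-2-yl]acetate, C9 ketone lactone | C=C1C(=O)O[C@@H]2/C=C(\C)CC/C=C(/C)C(=O)[C@@H](OC(=O)C[C@]3(C)CO3)[C@@H]12 | intermediate
44 | CNP0284481.1, (1(10)Z,4E)-germacradien-6,12-olide with 9-hydroxyl and 8-[(2R)-2-methyloxiran-2-yl]acetate | C=C1C(=O)O[C@@H]2/C=C(\C)CC/C=C(/C)[C@@H](O)[C@@H](OC(=O)C[C@]3(C)CO3)[C@@H]12 | target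

**Totals**
Total step count: 30.
Longest linear sequence: 27 steps (steps 1–25, 29 and 30); steps 26–28 form the acid branch.

**Three steps most likely to fail**

Step 8. Elimination of the homoallylic iodide and proton transfer may outrun C-alkylation of the hindered tetrasubstituted enolate, and the allylic silyl ether may be cleaved if the metal is overdosed. The fallback sets out from 8 and comes back at 12. The same reductively formed enolate is trapped with allyl bromide, a much better electrophile, to give the allyl aldol F1 with the same facial preference. Silylation as in step 9 gives the triethylsilyl ether F2. Anti-Markovnikov hydroboration of the monosubstituted alkene with disiamylborane (the 1,1-disubstituted alkene and the neopentyl ketone react far more slowly) and NaBO3 oxidation give the primary alcohol F3. Dess–Martin oxidation gives the aldehyde F4, and Wittig methylenation with Ph3P=CH2, which takes the aldehyde in preference to the hindered ketone, gives 12.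

Step 11. Attack opposite the axial C4 methyl may compete, so facial selectivity at C9 may be poor and the isopropenyl group may end on the wrong face. The fallback sets out from 14 and comes back at 19, and sets C9 by oxygen delivery instead of carbon delivery. The adduct of opposite C9 configuration F5 (alone or mixed with 17) is cyclised as in step 12 to the cis-fused decalin F6 and oxidised as in step 13 to the α-ketol F7. SmI2 in THF/MeOH removes the tertiary hydroxyl α to the ketone and gives the ketone F8, whose C9 is now an enolisable allylic CH. KN(SiMe3)2 forms the extended enolate, and the N-sulfonyloxaziridine of step 10 should hydroxylate C9 opposite the angular methyl, the normal direction for an electrophile, which gives 19 from either C9 epimer.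

Step 30. Hydride may reach the wrong face of the C9 carbonyl of the flexible ten-membered ring, or reduce the methylene lactone in conjugate fashion. The fallback sets out from 35 and comes back at 44. Ketone 35, whose benzylic ether on O8 chelates better than an ester, is reduced with Zn(BH4)2 under chelation control to the C9 alcohol F9. Chloroacetic anhydride and pyridine cap it as the chloroacetate F10, DDQ frees O8 to give F11, and esterification with 42 as in step 29 gives the diester F12. Thiourea with NaHCO3 in ethanol then removes only the chloroacetate and gives 44.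

**Further compounds**
F1 | step 8 | 4-allyl analogue of 11 (allyl trans to the C7 side chain, C5 hydroxyl cis) | C=CC[C@@]1(C)[C@H](O)C[C@@H](CC1=O)C(=C)CO[Si](C(C)C)(C(C)C)C(C)C
F2 | step 8 | C5 triethylsilyl ether of F1 | C=CC[C@@]1(C)[C@H](O[Si](CC)(CC)CC)C[C@@H](CC1=O)C(=C)CO[Si](C(C)C)(C(C)C)C(C)C
F3 | step 8 | 3-hydroxypropyl ketone from hydroboration of F2 | OCCC[C@@]1(C)[C@H](O[Si](CC)(CC)CC)C[C@@H](CC1=O)C(=C)CO[Si](C(C)C)(C(C)C)C(C)C
F4 | step 8 | aldehyde from oxidation of F3 | O=CCC[C@@]1(C)[C@H](O[Si](CC)(CC)CC)C[C@@H](CC1=O)C(=C)CO[Si](C(C)C)(C(C)C)C(C)C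
F5 | step 11 | C9 epimer of 17 | C=CCC[C@@]1(C)[C@H](O[Si](CC)(CC)CC)C[C@@H]([C@@H](O)[C@@]1(O)C(C)=C)C(=C)CO[Si](C(C)C)(C(C)C)C(C)C
F6 | step 11 | cis-fused decalin diol, C9 epimer of 18 | CC1=CCC[C@@]2(C)[C@H](O[Si](CC)(CC)CC)C[C@H](C(=C)CO[Si](C(C)C)(C(C)C)C(C)C)[C@@H](O)[C@@]12O
F7 | step 11 | C9 epimer of 19 | CC1=CCC[C@@]2(C)[C@H](O[Si](CC)(CC)CC)C[C@H](C(=C)CO[Si](C(C)C)(C(C)C)C(C)C)C(=O)[C@@]12O
F8 | step 11 | 9-deoxy C8 ketone, C9 configuration open | CC1=CCC[C@@]2(C)[C@H](O[Si](CC)(CC)CC)C[C@H](C(=C)CO[Si](C(C)C)(C(C)C)C(C)C)C(=O)C12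
F9 | step 30 | C9 alcohol of 35 (C9 as in the target), O8 4-methoxybenzyl | C=C1C(=O)O[C@@H]2/C=C(\C)CC/C=C(/C)[C@@H](O)[C@@H](OCc3ccc(OC)cc3)[C@@H]12
F10 | step 30 | C9 chloroacetate of F9 | C=C1C(=O)O[C@@H]2/C=C(\C)CC/C=C(/C)[C@@H](OC(=O)CCl)[C@@H](OCc3ccc(OC)cc3)[C@@H]12
F11 | step 30 | C8 alcohol, C9 chloroacetate | C=C1C(=O)O[C@@H]2/C=C(\C)CC/C=C(/C)[C@@H](OC(=O)CCl)[C@@H](O)[C@@H]12
F12 | step 30 | C8 epoxy ester, C9 chloroacetate | C=C1C(=O)O[C@@H]2/C=C(\C)CC/C=C(/C)[C@@H](OC(=O)CCl)[C@@H](OC(=O)C[C@]3(C)CO3)[C@@H]12
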